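**Assumption:** the target has no stereocentre and its diaryl ether axis rotates freely, so it is one achiral compound and no stereocontrol is needed.

## Retrosynthetic overview

- The target comes from its benzyl ether by O-debenzylation. The ring-A bromine comes from NH2 and that from NO2 (Sandmeyer); the ring-A OMe comes from OH.
- Key disconnection: ring A of the nitrophenol is cut into an aryloxyacetone (three ring carbons) and nitromalonaldehyde (three ring carbons). An intermolecular aldol condensation makes the first ring-A C–C bond and an intramolecular aldol condensation the second.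
- The aryloxyacetone comes from 2-(benzyloxy)-4,6-dibromophenol and chloroacetone. That phenol comes from 3,5-dibromosalicylaldehyde (CHO to OH by Baeyer–Villiger oxidation, with a MOM/benzyl protecting-group exchange).
- Ring order: ring B (the dibromophenol ring) is bought with both bromines in place; ring A (the bromo-methoxy ring) is built in step 6.

## Route

**Step 1**
Reactants: 1 3,5-dibromo-2-hydroxybenzaldehyde; 2 chloromethyl methyl ether (MOMCl)
Product: 3 3,5-dibromo-2-(methoxymethoxy)benzaldehyde
Conditions: MOMCl (1.5 equiv), i-Pr2NEt (2 equiv), CH2Cl2, 0 °C → rt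
Reagents that add atoms: chloromethyl methyl ether, COCCl
Why: Williamson-type O-alkylation of the acidic salicyl phenol by the reactive α-chloro ether masks the oxygen that will later carry ring A and turns the aldehyde into a 2-alkoxybenzaldehyde fit for Baeyer–Villiger oxidation.

**Step 2**
Reactants: 3 3,5-dibromo-2-(methoxymethoxy)benzaldehyde; 4 3-chloroperoxybenzoic acid (mCPBA)
Product: 6 3,5-dibromo-2-(methoxymethoxy)phenol, via aryl formate 5 (not isolated)
Conditions: mCPBA (1.6 equiv), CH2Cl2, 0 °C → rt, 16 h; then K2CO3 (cat.), MeOH, rt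
Reagents that add atoms: 3-chloroperoxybenzoic acid, O=C(OO)c1cccc(Cl)c1
Why: Baeyer–Villiger (Dakin-type) oxidation in which the ortho-alkoxy aryl group migrates to give the formate, which is methanolysed to the phenol while the MOM ether and aryl bromides are inert to peracid.

**Step 3**
Reactants: 6 3,5-dibromo-2-(methoxymethoxy)phenol; 7 benzyl bromide
Product: 8 1-(benzyloxy)-3,5-dibromo-2-(methoxymethoxy)benzene
Conditions: BnBr (1.2 equiv), K2CO3 (1.5 equiv), DMF, rt
Reagents that add atoms: benzyl bromide, BrCc1ccccc1
Why: Williamson etherification of the unhindered phenoxide puts an acid- and base-stable protecting group on the oxygen that ends as the free OH of ring B.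

**Step 4**
Reactants: 8 1-(benzyloxy)-3,5-dibromo-2-(methoxymethoxy)benzene
Product: 9 2-(benzyloxy)-4,6-dibromophenol
Conditions: conc. HCl (cat.), MeOH, 50 °C
Reagents that add atoms: none
Why: Acid-catalysed acetal exchange (MOM cleavage) frees only the acetal-protected oxygen, since benzyl aryl ethers and aryl bromides are stable to dilute methanolic HCl.

**Step 5**
Reactants: 9 2-(benzyloxy)-4,6-dibromophenol; 10 chloroacetone
Product: 11 1-[2-(benzyloxy)-4,6-dibromophenoxy]propan-2-one
Conditions: chloroacetone (1.3 equiv), K2CO3 (1.5 equiv), KI (cat.), acetone, reflux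
Reagents that add atoms: chloroacetone, CC(=O)CCl
Why: Williamson etherification by SN2 at the carbonyl-activated CH2Cl (iodide catalysis) is fast enough for this hindered phenoxide and delivers a ketone with two enolisable α-carbons.

**Step 6**
Reactants: 11 1-[2-(benzyloxy)-4,6-dibromophenoxy]propan-2-one; 12 sodium nitromalonaldehyde monohydrate
Product: 15 2-[2-(benzyloxy)-4,6-dibromophenoxy]-4-nitrophenol, via open-chain enal 13 (not isolated), via cyclic aldol 14 (not isolated)
Conditions: 12 (1.2 equiv, handled moist behind a shield), NaOH (1.2 equiv), EtOH/THF/H2O, 0 °C → rt, 48 h; then 2 M HCl to pH 2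
Reagents that add atoms: sodium nitromalonaldehyde monohydrate, [Na+].[O-]C=C(C=O)[N+](=O)[O-].O
Why: An intermolecular aldol condensation joins one α-carbon of the ketone to one formyl carbon, the second α-carbon closes ring A by intramolecular aldol condensation, and loss of two waters gives the aromatic 4-nitrophenol directly (classical nitromalonaldehyde [3+3] phenol synthesis); because both α-carbons end in the ring, the aryloxy group is necessarily ortho and the nitro group para to the new OH, and no stereocentre remains.

**Step 7**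
Reactants: 15 2-[2-(benzyloxy)-4,6-dibromophenoxy]-4-nitrophenol; 16 iodomethane
Product: 17 1-(benzyloxy)-3,5-dibromo-2-(2-methoxy-5-nitrophenoxy)benzene
Conditions: MeI (1.5 equiv), K2CO3 (2 equiv), DMF, rt
Reagents that add atoms: iodomethane, CI
Why: Williamson O-methylation of the acidic 4-nitrophenol is clean because it is the only free OH in the molecule.

**Step 8**
Reactants: 17 1-(benzyloxy)-3,5-dibromo-2-(2-methoxy-5-nitrophenoxy)benzene
Product: 18 3-[2-(benzyloxy)-4,6-dibromophenoxy]-4-methoxyaniline
Conditions: Fe powder (5 equiv), AcOH/EtOH, 70 °C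
Reagents that add atoms: none
Why: Béchamp reduction by electron transfer from Fe in AcOH converts the nitro group to the amine without the hydrodebromination or debenzylation that catalytic hydrogenation would risk.

**Step 9**
Reactants: 18 3-[2-(benzyloxy)-4,6-dibromophenoxy]-4-methoxyaniline; 19 tert-butyl nitrite; 20 CuBr2
Product: 22 1-(benzyloxy)-3,5-dibromo-2-(5-bromo-2-methoxyphenoxy)benzene, via arenediazonium bromide 21 (not isolated)
Conditions: t-BuONO (1.5 equiv), CuBr2 (1.2 equiv), MeCN, 0 °C → 60 °C, slow addition of 18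
Reagents that add atoms: CuBr2 (copper dibromide), [Cu+2].[Br-].[Br-]
Why: Sandmeyer bromination under non-aqueous Doyle conditions (alkyl nitrite diazotisation, copper-mediated bromine transfer) swaps N2 for Br at the same carbon, so the bromine sits para to OMe, and the neutral medium spares the benzyl ether.

**Step 10**
Reactants: 22 1-(benzyloxy)-3,5-dibromo-2-(5-bromo-2-methoxyphenoxy)benzene
Product: 24 3,5-dibromo-2-(5-bromo-2-methoxyphenoxy)phenol, via aryloxydichloroborane 23 (not isolated)
Conditions: BCl3 (1 M in CH2Cl2, 2.5 equiv), C6HMe5 (3 equiv), CH2Cl2, −78 °C, 45 min; then H2O, −78 °C → rt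
Reagents that add atoms: none
Why: Lewis-acid O-debenzylation with pentamethylbenzene as benzyl-cation scavenger cleaves the benzyl aryl ether at −78 °C while the methyl ether, the diaryl ether and the three aryl bromides are untouched.

## Compound list

1 | 3,5-dibromo-2-hydroxybenzaldehyde (3,5-dibromosalicylaldehyde) | O=Cc1cc(Br)cc(Br)c1O | starting material
2 | chloromethyl methyl ether | COCCl | starting material
3 | 3,5-dibromo-2-(methoxymethoxy)benzaldehyde | O=Cc1cc(Br)cc(Br)c1OCOC | intermediate
4 | 3-chloroperoxybenzoic acid | O=C(OO)c1cccc(Cl)c1 | starting material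
5 | 3,5-dibromo-2-(methoxymethoxy)phenyl formate (formed in the flask, not isolated) | O=COc1cc(Br)cc(Br)c1OCOC | intermediate
6 | 3,5-dibromo-2-(methoxymethoxy)phenol | Oc1cc(Br)cc(Br)c1OCOC | intermediate
7 | benzyl bromide | BrCc1ccccc1 | starting material
8 | 1-(benzyloxy)-3,5-dibromo-2-(methoxymethoxy)benzene | COCOc1c(Br)cc(Br)cc1OCc1ccccc1 | intermediate
9 | 2-(benzyloxy)-4,6-dibromophenol | Oc1c(Br)cc(Br)cc1OCc1ccccc1 | intermediate
10 | chloroacetone (1-chloropropan-2-one) | CC(=O)CCl | starting material
11 | 1-[2-(benzyloxy)-4,6-dibromophenoxy]propan-2-one | CC(=O)COc1c(Br)cc(Br)cc1OCc1ccccc1 | intermediate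
12 | sodium nitromalonaldehyde monohydrate (sodium 2-nitro-3-oxoprop-1-en-1-olate hydrate; delocalised anion, no fixed geometry) | [Na+].[O-]C=C(C=O)[N+](=O)[O-].O | starting material
13 | (3E)-4-[2-(benzyloxy)-4,6-dibromophenoxy]-2-nitro-5-oxohex-3-enal (present as its sodium salt, racemic at the labile C2, not isolated) | CC(=O)/C(Oc1c(Br)cc(Br)cc1OCc1ccccc1)=C\C(C=O)[N+](=O)[O-] | intermediate
14 | 2-[2-(benzyloxy)-4,6-dibromophenoxy]-5-hydroxy-4-nitrocyclohex-2-en-1-one (mixture of diastereomers, not isolated) | O=C1CC(O)C([N+](=O)[O-])C=C1Oc1c(Br)cc(Br)cc1OCc1ccccc1 | intermediate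
15 | 2-[2-(benzyloxy)-4,6-dibromophenoxy]-4-nitrophenol | Oc1ccc([N+](=O)[O-])cc1Oc1c(Br)cc(Br)cc1OCc1ccccc1 | intermediate
16 | iodomethane | CI | starting material
17 | 1-(benzyloxy)-3,5-dibromo-2-(2-methoxy-5-nitrophenoxy)benzene | COc1ccc([N+](=O)[O-])cc1Oc1c(Br)cc(Br)cc1OCc1ccccc1 | intermediate
18 | 3-[2-(benzyloxy)-4,6-dibromophenoxy]-4-methoxyaniline | COc1ccc(N)cc1Oc1c(Br)cc(Br)cc1OCc1ccccc1 | intermediate
19 | tert-butyl nitrite | CC(C)(C)ON=O | starting material
20 | CuBr2 (copper dibromide) | [Cu+2].[Br-].[Br-] | starting material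
21 | 3-[2-(benzyloxy)-4,6-dibromophenoxy]-4-methoxybenzenediazonium bromide (not isolated) | COc1ccc([N+]#N)cc1Oc1c(Br)cc(Br)cc1OCc1ccccc1.[Br-] | intermediate
22 | 1-(benzyloxy)-3,5-dibromo-2-(5-bromo-2-methoxyphenoxy)benzene | COc1ccc(Br)cc1Oc1c(Br)cc(Br)cc1OCc1ccccc1 | intermediate
23 | dichloro[3,5-dibromo-2-(5-bromo-2-methoxyphenoxy)phenoxy]borane (not isolated) | COc1ccc(Br)cc1Oc1c(Br)cc(Br)cc1OB(Cl)Cl | intermediate
24 | 3,5-dibromo-2-(5-bromo-2-methoxyphenoxy)phenol | COc1ccc(Br)cc1Oc1c(O)cc(Br)cc1Br | target

## Step count and risks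

Total step count: 10.
Longest linear sequence: 10 steps (1 to 24, fully linear).

**Most likely to fail: step 6 (double aldol ring construction).** The ketone is lipophilic and hindered, the condensation is slow, and hydroxide can degrade either partner. The fallback takes ring A from an arene instead. It sets out from phenol 9 and comes back to the route at 22, bypassing steps 5 to 9. Nucleophilic aromatic substitution of 9 on 4-bromo-2-fluorobenzaldehyde (Cs2CO3, DMAc, 110 °C; the fluoride is activated by the ortho formyl group) gives 2-[2-(benzyloxy)-4,6-dibromophenoxy]-4-bromobenzaldehyde F1. Baeyer–Villiger oxidation with mCPBA in CH2Cl2 gives 2-[2-(benzyloxy)-4,6-dibromophenoxy]-4-bromophenyl formate F2. Methanolysis (K2CO3 cat., MeOH) gives 2-[2-(benzyloxy)-4,6-dibromophenoxy]-4-bromophenol F3. O-methylation (MeI, K2CO3, DMF) then delivers 22.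

**Second: step 9 (Sandmeyer bromination).** The electron-rich aniline can be ring-brominated by CuBr2 before diazotisation, or the diazonium can be reduced to the arene. The fallback separates nitrogen removal from bromine introduction. It sets out from aniline 18 and comes back at 22. Hydrodediazoniation (t-BuONO, DMF, 60 °C) gives 1-(benzyloxy)-3,5-dibromo-2-(2-methoxyphenoxy)benzene F4, which is also the usual by-product of a failed Sandmeyer reaction and can be pooled. Electrophilic bromination (NBS, MeCN, rt) then goes para to the methoxy group, the strongest donor on the only activated ring, to give 22. The regiochemistry would be confirmed by NMR against material from step 9.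

**Third: step 2 (Baeyer–Villiger oxidation).** The aryl group is electron-poor and its alkoxy donor is twisted by two ortho neighbours, so hydride migration to the benzoic acid may compete. The fallback changes the migrating-group competition from aryl against hydrogen to aryl against methyl. It sets out from aldehyde 3 and comes back at 6. Addition of MeMgBr (THF, −78 °C) gives racemic 1-[3,5-dibromo-2-(methoxymethoxy)phenyl]ethan-1-ol F5. Dess–Martin periodinane (CH2Cl2, rt) gives 1-[3,5-dibromo-2-(methoxymethoxy)phenyl]ethan-1-one F6. Baeyer–Villiger oxidation (mCPBA, NaHCO3, CH2Cl2, reflux), in which aryl migrates in preference to methyl, gives 3,5-dibromo-2-(methoxymethoxy)phenyl acetate F7. Methanolysis (K2CO3 cat., MeOH) returns phenol 6.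

## Further compounds

F1 | step 6 | 2-[2-(benzyloxy)-4,6-dibromophenoxy]-4-bromobenzaldehyde | O=Cc1ccc(Br)cc1Oc1c(Br)cc(Br)cc1OCc1ccccc1
F2 | step 6 | 2-[2-(benzyloxy)-4,6-dibromophenoxy]-4-bromophenyl formate | O=COc1ccc(Br)cc1Oc1c(Br)cc(Br)cc1OCc1ccccc1
F3 | step 6 | 2-[2-(benzyloxy)-4,6-dibromophenoxy]-4-bromophenol | Oc1ccc(Br)cc1Oc1c(Br)cc(Br)cc1OCc1ccccc1
F4 | step 9 | 1-(benzyloxy)-3,5-dibromo-2-(2-methoxyphenoxy)benzene | COc1ccccc1Oc1c(Br)cc(Br)cc1OCc1ccccc1
F5 | step 2 | rac-1-[3,5-dibromo-2-(methoxymethoxy)phenyl]ethan-1-ol | CC(O)c1cc(Br)cc(Br)c1OCOC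
F6 | step 2 | 1-[3,5-dibromo-2-(methoxymethoxy)phenyl]ethan-1-one | CC(=O)c1cc(Br)cc(Br)c1OCOC
F7 | step 2 | 3,5-dibromo-2-(methoxymethoxy)phenyl acetate | CC(=O)Oc1cc(Br)cc(Br)c1OCOC
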